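I decide to carry one number through this flask, and the charge gives it: 30.0%. It is the reagent surplus, reagent charged minus starting material charged as a share of the starting material charged, and equal charges are its zero.

- amber: starting material 20 mM; reagent 26 mM; capture agent 3 mM; free catalyst 0.20 mM; run made earlier
- flask: starting material 20 mM; reagent 26.0 mM; capture agent 2.00 mM; free catalyst 0.20 mM; time 12 d

amber run (percent of the starting material charged)

| time / d | target / % |
|---|---|
| 0.208 | 33.3 |
| 0.333 | 48.8 |
| 0.417 | 59.1 |
| 0.625 | 74.0 |
| 1.04 | 82.9 |
| 1.67 | 82.6 |
| 2.50 | 78.9 |

(each reading ± 0.5 percentage points)

1. when, up to 12 d, the flask holds most target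
2. the amount of target, in percent of the starting material charged, at that time
3. earliest time at which at least nineteen twentieths of that best amount are there, in d
4. latest time at which they still are, in d

- no earlier run changes the charge of capture agent; that part of a forecast is a guess

I build the flask up by steps. The main step comes first, one reagent per starting material: it takes the starting material, the limiting reagent, to a ceiling of 100% target and leaves 6.00 mM of reagent over. The amber run has the same surplus, 30.0%, and its readings climb to 82.9% at 1.04 d.

Then I add the loss those readings show, down to 78.9% at 2.50 d. If reagent is taking target on, one for one, each point of surplus costs one point of target, and the loss ends at a floor of 70.0%. That floor is 84.4% of the amber peak reading, which is below the share of the best amount that the last two questions ask for, so I expect their window to shut well before 12 d.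

Last comes the capture agent, cut from 3 mM to 2.00 mM. No earlier run varies it, so I can only guess: I put the best a little above the amber reading and keep the window close to the amber one.

The forecast, guessing that “the agent holds target stoichiometrically and invisibly”, says 87.5% at 1.25 d, with the window from 0.7 d to 2.5 d.

The flask holds most target, 85.8%, at 1.13 d, above the amber reading, and keeps the asked share of it from 0.745 d to 2.35 d.

    reagent + free catalyst ⇌ catalyst intermediate A (K = 31.0 L mol⁻¹, k = 2500 L mol⁻¹ h⁻¹)
    starting material + catalyst intermediate A ⇌ catalyst intermediate B (K = 4300 L mol⁻¹, k = 18000 L mol⁻¹ h⁻¹)
    catalyst intermediate B → catalyst intermediate C (k = 17.0 h⁻¹)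
    catalyst intermediate C → free catalyst + target (k = 21.0 h⁻¹)
    reagent + target → over-reaction product (k = 0.870 L mol⁻¹ h⁻¹)
    catalyst intermediate A + capture agent → trapped intermediate (k = 190 L mol⁻¹ h⁻¹)

At 12.0 d the flask has 71.4% target and 28.6% over-reaction product, against my floor of 70.0%, with 0.406% of its reagent charge left. The neighbour charged with 6.5 mM of reagent sits on the other side of zero, at a surplus of −67.5%, so there reagent is the limiting reagent and the scale reads that share as starting material left over. In that neighbour reagent is down to 0% at 12.0 d, starting material stands at 67.9%, and target stands at 31.7%.

(Readings and results come from a simulation for substances that don't exist; scatter was added.)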